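The epoxycyclohexanediol ring is opened between its tertiary carbinol carbon C1' (the ring carbon bonded to the pyridone) and the adjacent epoxide carbon C2'. Because both carbons bear oxygen, this bond is made by a SmI2 ketone–aldehyde pinacol cyclisation of an open-chain pyridyl keto-aldehyde whose C2'–C5' carbons and two stereocentres come from D-threitol. In one operation the step closes the carbocycle and sets C1' and C2' as a cis-diol anti to O3'; C2' mesylation and invertive closure by O3' then give the epoxide trans to both hydroxyls. The trans-decalin arises from (S)-citronellal by an intramolecular Diels–Alder reaction and is attached through a C3-lithiated pyridine.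

Key step: step 13

Remark: C1'–C6' number the cyclohexane ring (C1' carries the pyridone and a hydroxyl, C2'/C3' the epoxide, C4' the secondary hydroxyl); the decalin is numbered as an octahydronaphthalene (C1 propenyl, C2 acyl). Compounds 1, 9 and 15 are assumed to be purchasable.

Step 1
Reactants: 1 (S)-citronellal
Product: 2 (1E,4S)-1-iodo-4,8-dimethylnona-1,7-diene
Conditions: CHI3, CrCl2, THF/dioxane, 0 °C → rt
Reagents that add atoms: iodoform, IC(I)I
Why: Takai iodo-olefination, in which the geminal dichromium carbenoid formed from CHI3 and CrCl2 adds to the aldehyde and eliminates to the (E)-vinyl iodide; the stereocentre and the trisubstituted alkene are not touched.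

Step 2
Reactants: 2 (1E,4S)-1-iodo-4,8-dimethylnona-1,7-diene
Product: 3 (2E,6S,8E)-9-iodo-2,6-dimethylnona-2,8-dien-1-ol
Conditions: SeO2 (cat.), t-BuOOH, CH2Cl2, 0 °C → rt
Reagents that add atoms: tert-butyl hydroperoxide, CC(C)(C)OO
Why: Selenium-dioxide allylic oxidation (ene reaction then [2,3]-shift) should attack the electron-rich trisubstituted alkene at its (E)-methyl group and leave the vinyl iodide alone.

Step 3
Reactants: 3 (2E,6S,8E)-9-iodo-2,6-dimethylnona-2,8-dien-1-ol
Product: 5 (2E,4E,8S,10E)-11-iodo-N-methoxy-N,4,8-trimethylundeca-2,4,10-trienamide, via enal 4 (not isolated)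
Conditions: MnO2, Ph3P=CHC(O)N(OMe)Me, toluene, 80 °C
Reagents that add atoms: N-methoxy-N-methyl-2-(triphenylphosphoranylidene)acetamide, CON(C)C(=O)C=P(c1ccccc1)(c1ccccc1)c1ccccc1
Why: Tandem allylic oxidation–Wittig olefination, in which the enal is trapped as it forms by the stabilised ylide and should give the (2E,4E)-dienamide.

Step 4
Reactants: 5 (2E,4E,8S,10E)-11-iodo-N-methoxy-N,4,8-trimethylundeca-2,4,10-trienamide
Product: 6 (2E,4E,8S,10E,12E)-N-methoxy-N,4,8-trimethyltetradeca-2,4,10,12-tetraenamide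
Conditions: (E)-MeCH=CHB(OH)2, Pd(PPh3)4 (cat.), K2CO3, THF/H2O, 60 °C
Reagents that add atoms: (E)-prop-1-enylboronic acid, C/C=C/B(O)O
Why: Suzuki–Miyaura coupling of two alkenyl partners proceeds with retention of both alkene geometries and should give the (E,E)-diene.

Step 5
Reactants: 6 (2E,4E,8S,10E,12E)-N-methoxy-N,4,8-trimethyltetradeca-2,4,10,12-tetraenamide
Product: 7 (1R,2R,4aS,7S,8aR)-N-methoxy-N,4,7-trimethyl-1-[(E)-prop-1-enyl]-1,2,4a,5,6,7,8,8a-octahydronaphthalene-2-carboxamide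
Conditions: toluene (dilute), BHT (cat.), 170 °C, sealed tube
Reagents that add atoms: none
Why: Thermal intramolecular Diels–Alder reaction with the electron-poor dienamide as diene and the proximal alkene of the hexadiene as dienophile; a chair-like tether with the C7 methyl equatorial and the C4 methyl on the diene should favour the trans-fused adduct, the (E)-dienophile places the propenyl group equatorial at C1, and the (E,E)-diene places the amide axial at C2 (cis to propenyl), which is corrected in step 19.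

Step 6
Reactants: 7 (1R,2R,4aS,7S,8aR)-N-methoxy-N,4,7-trimethyl-1-[(E)-prop-1-enyl]-1,2,4a,5,6,7,8,8a-octahydronaphthalene-2-carboxamide
Product: 8 (1R,2R,4aS,7S,8aR)-4,7-dimethyl-1-[(E)-prop-1-enyl]-1,2,4a,5,6,7,8,8a-octahydronaphthalene-2-carbaldehyde
Conditions: LiAlH4, THF, −78 → 0 °C; aqueous work-up
Reagents that add atoms: none
Why: Hydride reduction of an N-methoxy-N-methyl amide stops at the aldehyde oxidation level; partial epimerisation at C2 would be harmless because that centre is equilibrated in step 19.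

Step 7
Reactants: 9 (4R,5R)-2,2-dimethyl-1,3-dioxolane-4,5-dimethanol (2,3-O-isopropylidene-D-threitol)
Product: 11 [(4R,5R)-5-(benzyloxymethyl)-2,2-dimethyl-1,3-dioxolan-4-yl]methanol, via sodium alkoxide 10 (not isolated)
Conditions: NaH (1 equiv), BnBr (1 equiv), THF, 0 °C → rt
Reagents that add atoms: benzyl bromide, BrCc1ccccc1
Why: Williamson etherification of one of the two homotopic hydroxyls of the C2-symmetric diol; both stereocentres (later C3' and C4') come from the chiral pool.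

Step 8
Reactants: 11 [(4R,5R)-5-(benzyloxymethyl)-2,2-dimethyl-1,3-dioxolan-4-yl]methanol
Product: 13 (2E)-3-[(4R,5R)-5-(benzyloxymethyl)-2,2-dimethyl-1,3-dioxolan-4-yl]-N-methoxy-N-methylprop-2-enamide, via aldehyde 12 (not isolated)
Conditions: PhI(OAc)2, TEMPO (cat.), CH2Cl2, rt; then Ph3P=CHC(O)N(OMe)Me, rt → 40 °C
Reagents that add atoms: N-methoxy-N-methyl-2-(triphenylphosphoranylidene)acetamide, CON(C)C(=O)C=P(c1ccccc1)(c1ccccc1)c1ccccc1
Why: One-pot oxoammonium (TEMPO) oxidation and Wittig olefination with a stabilised ylide should give the (E)-enamide without epimerising the labile α-alkoxy aldehyde.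

Step 9
Reactants: 13 (2E)-3-[(4R,5R)-5-(benzyloxymethyl)-2,2-dimethyl-1,3-dioxolan-4-yl]-N-methoxy-N-methylprop-2-enamide
Product: 14 3-[(4R,5R)-5-(hydroxymethyl)-2,2-dimethyl-1,3-dioxolan-4-yl]-N-methoxy-N-methylpropanamide
Conditions: H2 (1 atm), Pd/C, EtOH, rt
Reagents that add atoms: none
Why: Heterogeneous hydrogenation saturates the alkene and hydrogenolyses the benzyl ether in one operation, before any pyridine is present.

Step 10
Reactants: 15 5-bromo-2,4-dichloropyridine
Product: 16 5-bromo-2,4-bis[2-(trimethylsilyl)ethoxy]pyridine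
Conditions: Me3SiCH2CH2OH, NaH, DMF, 0 → 80 °C
Reagents that add atoms: 2-(trimethylsilyl)ethanol, C[Si](C)(C)CCO
Why: Twofold nucleophilic aromatic substitution by the alkoxide (C4 first, C2 on heating); the C5 bromide is not activated and should stay.

Step 11
Reactants: 16 5-bromo-2,4-bis[2-(trimethylsilyl)ethoxy]pyridine, 14 3-[(4R,5R)-5-(hydroxymethyl)-2,2-dimethyl-1,3-dioxolan-4-yl]-N-methoxy-N-methylpropanamide
Product: 19 1-{4,6-bis[2-(trimethylsilyl)ethoxy]pyridin-3-yl}-3-[(4R,5R)-5-(hydroxymethyl)-2,2-dimethyl-1,3-dioxolan-4-yl]propan-1-one, via lithium alkoxide 17 (not isolated), via aryllithium 18 (not isolated)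
Conditions: 14, LiN(SiMe3)2, THF, −78 °C; 16, n-BuLi, THF, −78 °C; combine, −78 → −30 °C; then H2O
Reagents that add atoms: none
Why: Bromine–lithium exchange and acylation of the aryllithium by the N-methoxy-N-methyl amide (ketone synthesis without over-addition), with the hydroxyl masked as its lithium alkoxide.

Step 12
Reactants: 19 1-{4,6-bis[2-(trimethylsilyl)ethoxy]pyridin-3-yl}-3-[(4R,5R)-5-(hydroxymethyl)-2,2-dimethyl-1,3-dioxolan-4-yl]propan-1-one
Product: 20 (4S,5R)-5-(3-{4,6-bis[2-(trimethylsilyl)ethoxy]pyridin-3-yl}-3-oxopropyl)-2,2-dimethyl-1,3-dioxolane-4-carbaldehyde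
Conditions: Dess–Martin periodinane, CH2Cl2, 0 °C → rt
Reagents that add atoms: none
Why: Dess–Martin oxidation of the primary alcohol under non-basic conditions should keep the α-stereocentre (C3') intact.

Step 13
Reactants: 20 (4S,5R)-5-(3-{4,6-bis[2-(trimethylsilyl)ethoxy]pyridin-3-yl}-3-oxopropyl)-2,2-dimethyl-1,3-dioxolane-4-carbaldehyde
Product: 21 (3aR,4R,5R,7aR)-5-{4,6-bis[2-(trimethylsilyl)ethoxy]pyridin-3-yl}-2,2-dimethylhexahydro-1,3-benzodioxole-4,5-diol
Conditions: SmI2 (2.5 equiv), t-BuOH, THF, −78 → −20 °C; then H2O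
Reagents that add atoms: none
Why: Single-electron transfer from SmI2 to the conjugated aryl ketone gives a trivalent-samarium ketyl whose carbon C1' adds to the tethered aldehyde carbon C2' (6-exo-trig closure of the cyclohexane ring), and a second electron transfer and protonation deliver the diol. The closest known reaction type is the SmI2-mediated intramolecular ketone–aldehyde pinacol cyclisation of carbohydrate-derived dicarbonyls. The two new hydroxyls at C1' and C2' should be cis because the samarium ion bridges both oxygens in the transition state. The C2' oxygen should be trans to the C3' acetonide oxygen through dipole and steric repulsion in a chair that keeps the trans-dioxolane and the aryl group equatorial. The step needs facial selectivity at C2', secured by the C3' stereocentre in the rigid dioxolane, and cyclisation in preference to simple reduction or loss of the α-alkoxy group, secured by the fast six-membered closure at low temperature without HMPA.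

Step 14
Reactants: 21 (3aR,4R,5R,7aR)-5-{4,6-bis[2-(trimethylsilyl)ethoxy]pyridin-3-yl}-2,2-dimethylhexahydro-1,3-benzodioxole-4,5-diol
Product: 22 (3aS,4R,5R,7aR)-5-{4,6-bis[2-(trimethylsilyl)ethoxy]pyridin-3-yl}-5-hydroxy-2,2-dimethylhexahydro-1,3-benzodioxol-4-yl methanesulfonate
Conditions: MsCl, Et3N, CH2Cl2, −20 → 0 °C
Reagents that add atoms: methanesulfonyl chloride, CS(=O)(=O)Cl
Why: Selective sulfonylation of the secondary C2' hydroxyl; the tertiary C1' hydroxyl should not react under these conditions.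

Step 15
Reactants: 22 (3aS,4R,5R,7aR)-5-{4,6-bis[2-(trimethylsilyl)ethoxy]pyridin-3-yl}-5-hydroxy-2,2-dimethylhexahydro-1,3-benzodioxol-4-yl methanesulfonate
Product: 24 (1S,2R,5R,6S)-2-{4,6-bis[2-(trimethylsilyl)ethoxy]pyridin-3-yl}-7-oxabicyclo[4.1.0]heptane-2,5-diol, via triol mesylate 23 (not isolated)
Conditions: AcOH/H2O (4:1), 40 °C; evaporate; then K2CO3, MeOH, 0 °C → rt
Reagents that add atoms: none
Why: Acidic hydrolysis of the strained trans-fused acetonide frees O3' and O4', and base then effects intramolecular SN2 displacement of the C2' mesylate by the anti-disposed O3' (inversion at C2'), which places the epoxide trans to both hydroxyls.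

Step 16
Reactants: 24 (1S,2R,5R,6S)-2-{4,6-bis[2-(trimethylsilyl)ethoxy]pyridin-3-yl}-7-oxabicyclo[4.1.0]heptane-2,5-diol
Product: 25 5-[(1S,2R,5R,6R)-2,5-bis(triethylsilyloxy)-7-oxabicyclo[4.1.0]heptan-2-yl]-2,4-bis[2-(trimethylsilyl)ethoxy]pyridine
Conditions: Et3SiOTf, 2,6-lutidine, CH2Cl2, −78 → 0 °C
Reagents that add atoms: triethylsilyl trifluoromethanesulfonate, CC[Si](CC)(CC)OS(=O)(=O)C(F)(F)F
Why: Silylation with the silyl triflate protects both the secondary and the tertiary hydroxyl for the organolithium and oxidation steps (configuration unchanged).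

Step 17
Reactants: 25 5-[(1S,2R,5R,6R)-2,5-bis(triethylsilyloxy)-7-oxabicyclo[4.1.0]heptan-2-yl]-2,4-bis[2-(trimethylsilyl)ethoxy]pyridine, 8 (1R,2R,4aS,7S,8aR)-4,7-dimethyl-1-[(E)-prop-1-enyl]-1,2,4a,5,6,7,8,8a-octahydronaphthalene-2-carbaldehyde
Product: 27 {2,4-bis[2-(trimethylsilyl)ethoxy]-5-[(1S,2R,5R,6R)-2,5-bis(triethylsilyloxy)-7-oxabicyclo[4.1.0]heptan-2-yl]pyridin-3-yl}{(1R,2R,4aS,7S,8aR)-4,7-dimethyl-1-[(E)-prop-1-enyl]-1,2,4a,5,6,7,8,8a-octahydronaphthalen-2-yl}methanol (both carbinol epimers), via aryllithium 26 (not isolated)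
Conditions: n-BuLi, THF, −78 → −30 °C; then 8, −78 °C; then H2O
Reagents that add atoms: none
Why: Directed ortho-lithiation at pyridine C3, the position between the two alkoxy groups, and 1,2-addition of the aryllithium to the aldehyde; the carbinol configuration is irrelevant because it is oxidised next.

Step 18
Reactants: 27 the carbinol from step 17
Product: 28 {2,4-bis[2-(trimethylsilyl)ethoxy]-5-[(1S,2R,5R,6R)-2,5-bis(triethylsilyloxy)-7-oxabicyclo[4.1.0]heptan-2-yl]pyridin-3-yl}{(1R,2R,4aS,7S,8aR)-4,7-dimethyl-1-[(E)-prop-1-enyl]-1,2,4a,5,6,7,8,8a-octahydronaphthalen-2-yl}methanone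
Conditions: Dess–Martin periodinane, CH2Cl2, rt
Reagents that add atoms: none
Why: Dess–Martin oxidation of the hindered secondary carbinol to the aryl ketone should tolerate the silyl ethers, the epoxide and the alkenes.

Step 19
Reactants: 28 the (2R)-ketone from step 18
Product: 29 {2,4-bis[2-(trimethylsilyl)ethoxy]-5-[(1S,2R,5R,6R)-2,5-bis(triethylsilyloxy)-7-oxabicyclo[4.1.0]heptan-2-yl]pyridin-3-yl}{(1R,2S,4aS,7S,8aR)-4,7-dimethyl-1-[(E)-prop-1-enyl]-1,2,4a,5,6,7,8,8a-octahydronaphthalen-2-yl}methanone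
Conditions: DBU (cat.), toluene, rt → 40 °C
Reagents that add atoms: none
Why: Base-mediated epimerisation through the enolate of the β,γ-unsaturated ketone should move the bulky acyl group from the axial to the equatorial position (thermodynamic control, trans to the propenyl group), which sets decalin C2.

Step 20
Reactants: 29 the (2S)-ketone from step 19
Product: 30 target CNP0494338.1, 3-{[(1R,2S,4aS,7S,8aR)-4,7-dimethyl-1-[(E)-prop-1-enyl]-1,2,4a,5,6,7,8,8a-octahydronaphthalen-2-yl]carbonyl}-5-[(1S,2R,5R,6S)-2,5-dihydroxy-7-oxabicyclo[4.1.0]heptan-2-yl]-4-hydroxypyridin-2(1H)-one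
Conditions: Bu4NF, THF, 0 °C → rt; pH 5 buffer
Reagents that add atoms: none
Why: Fluoride-induced desilylation cleaves the two triethylsilyl ethers and, by β-elimination of ethene and fluorotrimethylsilane, the two 2-(trimethylsilyl)ethyl ethers; the freed dihydroxypyridine should rest as the 4-hydroxy-2-pyridone tautomer.

Compound list
1 | (S)-citronellal, (3S)-3,7-dimethyloct-6-enal | O=CC[C@@H](C)CCC=C(C)C | starting material
2 | (1E,4S)-1-iodo-4,8-dimethylnona-1,7-diene | I/C=C/C[C@@H](C)CCC=C(C)C | intermediate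
3 | (2E,6S,8E)-9-iodo-2,6-dimethylnona-2,8-dien-1-ol | I/C=C/C[C@@H](C)CC/C=C(\C)CO | intermediate
4 | (2E,6S,8E)-9-iodo-2,6-dimethylnona-2,8-dienal | I/C=C/C[C@@H](C)CC/C=C(\C)C=O | intermediate
5 | (2E,4E,8S,10E)-11-iodo-N-methoxy-N,4,8-trimethylundeca-2,4,10-trienamide | I/C=C/C[C@@H](C)CC/C=C(C)/C=C/C(=O)N(C)OC | intermediate
6 | (2E,4E,8S,10E,12E)-N-methoxy-N,4,8-trimethyltetradeca-2,4,10,12-tetraenamide | C/C=C/C=C/C[C@@H](C)CC/C=C(C)/C=C/C(=O)N(C)OC | intermediate
7 | (1R,2R,4aS,7S,8aR)-N-methoxy-N,4,7-trimethyl-1-[(E)-prop-1-enyl]-1,2,4a,5,6,7,8,8a-octahydronaphthalene-2-carboxamide | C/C=C/[C@@H]1[C@H]2C[C@@H](C)CC[C@@H]2C(C)=C[C@@H]1C(=O)N(C)OC | intermediate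
8 | (1R,2R,4aS,7S,8aR)-4,7-dimethyl-1-[(E)-prop-1-enyl]-1,2,4a,5,6,7,8,8a-octahydronaphthalene-2-carbaldehyde | C/C=C/[C@@H]1[C@H]2C[C@@H](C)CC[C@@H]2C(C)=C[C@@H]1C=O | intermediate
9 | (4R,5R)-2,2-dimethyl-1,3-dioxolane-4,5-dimethanol (2,3-O-isopropylidene-D-threitol) | OC[C@H]1OC(C)(C)O[C@@H]1CO | starting material
10 | monosodium alkoxide of 9 | [Na+].[O-]C[C@H]1OC(C)(C)O[C@@H]1CO | intermediate
11 | [(4R,5R)-5-(benzyloxymethyl)-2,2-dimethyl-1,3-dioxolan-4-yl]methanol | c1ccccc1COC[C@H]1OC(C)(C)O[C@@H]1CO | intermediate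
12 | (4S,5R)-5-(benzyloxymethyl)-2,2-dimethyl-1,3-dioxolane-4-carbaldehyde | c1ccccc1COC[C@H]1OC(C)(C)O[C@@H]1C=O | intermediate
13 | (2E)-3-[(4R,5R)-5-(benzyloxymethyl)-2,2-dimethyl-1,3-dioxolan-4-yl]-N-methoxy-N-methylprop-2-enamide | c1ccccc1COC[C@H]1OC(C)(C)O[C@@H]1/C=C/C(=O)N(C)OC | intermediate
14 | 3-[(4R,5R)-5-(hydroxymethyl)-2,2-dimethyl-1,3-dioxolan-4-yl]-N-methoxy-N-methylpropanamide | OC[C@H]1OC(C)(C)O[C@@H]1CCC(=O)N(C)OC | intermediate
15 | 5-bromo-2,4-dichloropyridine | Clc1cc(Cl)c(Br)cn1 | starting material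
16 | 5-bromo-2,4-bis[2-(trimethylsilyl)ethoxy]pyridine | C[Si](C)(C)CCOc1cc(OCC[Si](C)(C)C)c(Br)cn1 | intermediate
17 | lithium alkoxide of 14 | [Li+].[O-]C[C@H]1OC(C)(C)O[C@@H]1CCC(=O)N(C)OC | intermediate
18 | {4,6-bis[2-(trimethylsilyl)ethoxy]pyridin-3-yl}lithium | [Li]c1cnc(OCC[Si](C)(C)C)cc1OCC[Si](C)(C)C | intermediate
19 | 1-{4,6-bis[2-(trimethylsilyl)ethoxy]pyridin-3-yl}-3-[(4R,5R)-5-(hydroxymethyl)-2,2-dimethyl-1,3-dioxolan-4-yl]propan-1-one | OC[C@H]1OC(C)(C)O[C@@H]1CCC(=O)c1cnc(OCC[Si](C)(C)C)cc1OCC[Si](C)(C)C | intermediate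
20 | (4S,5R)-5-(3-{4,6-bis[2-(trimethylsilyl)ethoxy]pyridin-3-yl}-3-oxopropyl)-2,2-dimethyl-1,3-dioxolane-4-carbaldehyde | O=C[C@H]1OC(C)(C)O[C@@H]1CCC(=O)c1cnc(OCC[Si](C)(C)C)cc1OCC[Si](C)(C)C | intermediate
21 | (3aR,4R,5R,7aR)-5-{4,6-bis[2-(trimethylsilyl)ethoxy]pyridin-3-yl}-2,2-dimethylhexahydro-1,3-benzodioxole-4,5-diol | C[Si](C)(C)CCOc1cc(OCC[Si](C)(C)C)c(cn1)[C@]1(O)CC[C@H]2OC(C)(C)O[C@@H]2[C@H]1O | intermediate
22 | (3aS,4R,5R,7aR)-5-{4,6-bis[2-(trimethylsilyl)ethoxy]pyridin-3-yl}-5-hydroxy-2,2-dimethylhexahydro-1,3-benzodioxol-4-yl methanesulfonate | C[Si](C)(C)CCOc1cc(OCC[Si](C)(C)C)c(cn1)[C@]1(O)CC[C@H]2OC(C)(C)O[C@@H]2[C@H]1OS(C)(=O)=O | intermediate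
23 | (1R,2R,5R,6S)-2-{4,6-bis[2-(trimethylsilyl)ethoxy]pyridin-3-yl}-2,5,6-trihydroxycyclohexyl methanesulfonate | C[Si](C)(C)CCOc1cc(OCC[Si](C)(C)C)c(cn1)[C@]1(O)CC[C@@H](O)[C@H](O)[C@H]1OS(C)(=O)=O | intermediate
24 | (1S,2R,5R,6S)-2-{4,6-bis[2-(trimethylsilyl)ethoxy]pyridin-3-yl}-7-oxabicyclo[4.1.0]heptane-2,5-diol | C[Si](C)(C)CCOc1cc(OCC[Si](C)(C)C)c(cn1)[C@]1(O)CC[C@@H](O)[C@@H]2O[C@@H]21 | intermediate
25 | 5-[(1S,2R,5R,6R)-2,5-bis(triethylsilyloxy)-7-oxabicyclo[4.1.0]heptan-2-yl]-2,4-bis[2-(trimethylsilyl)ethoxy]pyridine (bis-silyl ether of 24) | C[Si](C)(C)CCOc1cc(OCC[Si](C)(C)C)c(cn1)[C@]1(O[Si](CC)(CC)CC)CC[C@@H](O[Si](CC)(CC)CC)[C@@H]2O[C@@H]21 | intermediate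
26 | 3-lithio derivative of 25 | C[Si](C)(C)CCOc1ncc(c(OCC[Si](C)(C)C)c1[Li])[C@]1(O[Si](CC)(CC)CC)CC[C@@H](O[Si](CC)(CC)CC)[C@@H]2O[C@@H]21 | intermediate
27 | carbinol from 26 and 8 (both carbinol epimers; decalin C2 as in 8) | C/C=C/[C@@H]1[C@H]2C[C@@H](C)CC[C@@H]2C(C)=C[C@@H]1C(O)c3c(OCC[Si](C)(C)C)ncc(c3OCC[Si](C)(C)C)[C@]4(O[Si](CC)(CC)CC)CC[C@@H](O[Si](CC)(CC)CC)[C@@H]5O[C@@H]54 | intermediate
28 | aryl ketone with decalin (1R,2R,4aS,7S,8aR), acyl group axial | C/C=C/[C@@H]1[C@H]2C[C@@H](C)CC[C@@H]2C(C)=C[C@@H]1C(=O)c3c(OCC[Si](C)(C)C)ncc(c3OCC[Si](C)(C)C)[C@]4(O[Si](CC)(CC)CC)CC[C@@H](O[Si](CC)(CC)CC)[C@@H]5O[C@@H]54 | intermediate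
29 | aryl ketone with decalin (1R,2S,4aS,7S,8aR), acyl group equatorial | C/C=C/[C@@H]1[C@H]2C[C@@H](C)CC[C@@H]2C(C)=C[C@H]1C(=O)c3c(OCC[Si](C)(C)C)ncc(c3OCC[Si](C)(C)C)[C@]4(O[Si](CC)(CC)CC)CC[C@@H](O[Si](CC)(CC)CC)[C@@H]5O[C@@H]54 | intermediate
30 | target CNP0494338.1 | C/C=C/[C@@H]1[C@H]2C[C@@H](C)CC[C@@H]2C(C)=C[C@H]1C(=O)c1c(O)c([C@]2(O)CC[C@@H](O)[C@@H]3O[C@@H]32)c[nH]c1=O | target

Total step count: 20. Longest linear sequence: 13 steps (steps 7–9 and 11–20, from 9).

Steps most likely to fail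

Step 13. The reductive coupling may show poor facial selectivity at the aldehyde carbon, or the carbonyls may be reduced without ring closure, or the α-alkoxy group may be lost. The same C1'–C2' bond would then be closed from 20 by polarity inversion. An N-heterocyclic-carbene-catalysed intramolecular crossed benzoin reaction (triazolium precatalyst, DBU, THF) adds the aldehyde carbon C2' as an acyl anion equivalent to the aryl ketone. It should give the cyclic 2-hydroxy ketone F1 with the aryl group equatorial. Reduction with NaBH4 (axial hydride delivery, giving the C2' hydroxyl cis to the tertiary hydroxyl and trans to O3') would return to diol 21.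

Step 5. The cycloaddition may take the competing mode in which the propenyl-bearing diene acts as the four-electron partner, the cis-fused adduct may form, or the tetraene may polymerise. The competing diene would then be masked as an enyne. Sonogashira coupling of iodide 5 with propyne (Pd(PPh3)2Cl2, CuI, Et3N) should give the trienynamide F2. Its thermal intramolecular Diels–Alder reaction can only use the dienamide as diene and should give the 1-propynyl decalin amide F3. Ruthenium-catalysed trans-selective semihydrogenation ([Cp*Ru(cod)Cl], H2) would convert the alkyne into the (E)-propenyl group and rejoin the route at 7.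

Step 19. Equilibration of the silylated ketone may lead to migration of the ring double bond into conjugation, or may stop at an unfavourable ratio. The epimerisation would then be moved to the unprotected stage. Fluoride deprotection of 28 (Bu4NF, THF) should give the C2 epimer of the target F4. In F4 the acyl group is held coplanar with the pyridone by the hydrogen bond to the 4-hydroxyl, so it should be more strongly biased towards the equatorial position. Mild amine base (Et3N, MeOH) should then equilibrate it to target 30.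

Further compounds
F1 | step 13 | (3aS,5R,7aR)-5-{4,6-bis[2-(trimethylsilyl)ethoxy]pyridin-3-yl}-5-hydroxy-2,2-dimethylhexahydro-1,3-benzodioxol-4-one | C[Si](C)(C)CCOc1cc(OCC[Si](C)(C)C)c(cn1)[C@]1(O)CC[C@H]2OC(C)(C)O[C@@H]2C1=O
F2 | step 5 | (2E,4E,8S,10E)-N-methoxy-N,4,8-trimethyltetradeca-2,4,10-trien-12-ynamide | CC#C/C=C/C[C@@H](C)CC/C=C(C)/C=C/C(=O)N(C)OC
F3 | step 5 | (1R,2S,4aS,7S,8aS)-N-methoxy-N,4,7-trimethyl-1-(prop-1-ynyl)-1,2,4a,5,6,7,8,8a-octahydronaphthalene-2-carboxamide | CC#C[C@@H]1[C@H]2C[C@@H](C)CC[C@@H]2C(C)=C[C@@H]1C(=O)N(C)OC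
F4 | step 19 | C2 epimer of the target (decalin 1R,2R,4aS,7S,8aR) | C/C=C/[C@@H]1[C@H]2C[C@@H](C)CC[C@@H]2C(C)=C[C@@H]1C(=O)c1c(O)c([C@]2(O)CC[C@@H](O)[C@@H]3O[C@@H]32)c[nH]c1=O
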